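**Retrosynthetic overview**
1. Target 23 ⇐ bis-silyl ether 22. Ring A (pyran) closes last: C4–C4a and O2–C3 are cut back to enone alcohol 16 and sulfoxonium ylide 20 (hydroxyl-directed rhodium-catalysed alkenyl C–H acylmethylation, then cyclodehydration).
2. 16 ⇐ keto-diol 7 + aroyl chloride 13 (ester at O8), followed by C4a=C5 desaturation and PMB removal.
3. 7 ⇐ enone 6 (syn-dihydroxylation anti to the C8a arm sets C7 and C8); ring B of 6 ⇐ aldehyde 3 + ethyl vinyl ketone 4 (organocatalytic Michael addition sets C8a, then aldol condensation).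
4. 13 ⇐ orsellinic acid 11 ⇐ two molecules of methyl acetoacetate 8; 20 ⇐ crotonyl chloride 17 + trimethylsulfoxonium iodide 18.
5. Ring order: orsellinate arene (separate branch), then ring B, then ring A; fragments A (core), B (arene), C (C3/C4 and propenyl).

Assumption: the SMILES is read as (7R,8R,8aR); atom labels follow isochromene numbering (C1, O2, C3, C4, C4a, C5–C8, C8a). PMB = 4-methoxybenzyl, TBS = tert-butyldimethylsilyl, Cp* = pentamethylcyclopentadienyl, HFIP = 1,1,1,3,3,3-hexafluoropropan-2-ol.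

**Fragment A (core)**

Step 1
Reactants: 1 propane-1,3-diol
Product: 2 3-[(4-methoxybenzyl)oxy]propan-1-ol
Conditions: NaH (1.0 equiv), THF/DMF, 0 °C; PMBCl (0.9 equiv), Bu4NI (cat.), 0 °C→rt (diol in excess)
Reagents that add atoms: 4-methoxybenzyl chloride, COc1ccc(CCl)cc1
Why: Williamson etherification of the mono-alkoxide of a symmetric diol gives the mono-PMB ether; no stereocentre.

Step 2
Reactants: 2 3-[(4-methoxybenzyl)oxy]propan-1-ol
Product: 3 3-[(4-methoxybenzyl)oxy]propanal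
Conditions: TEMPO (10 mol%), PhI(OAc)2 (1.1 equiv), CH2Cl2, rt
Reagents that add atoms: none
Why: TEMPO/oxoammonium oxidation stops cleanly at the aldehyde and tolerates the PMB ether.

Step 3
Reactants: 3 3-[(4-methoxybenzyl)oxy]propanal; 4 pent-1-en-3-one (ethyl vinyl ketone)
Product: 6 (S)-4-{[(4-methoxybenzyl)oxy]methyl}-2-methylcyclohex-2-en-1-one, via keto-aldehyde 5 (not isolated)
Conditions: (R)-2-[methoxy(diphenyl)methyl]pyrrolidine (5 mol%), ethyl 3,4-dihydroxybenzoate (20 mol%), neat, 4 °C; then i-PrOH, LiOH (0.5 equiv), 0 °C→rt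
Reagents that add atoms: none
Why: Enamine-catalysed Michael addition (Gellman/Hayashi type) sets C8a, because the (R)-catalyst shields one enamine face and gives (R)-5 (R because CH2OPMB outranks the new chain); intramolecular aldol condensation of the ethyl ketone onto the aldehyde then closes ring B, and low temperature limits epimerisation or loss of the β-alkoxy group.

Step 4
Reactants: 6 (S)-4-{[(4-methoxybenzyl)oxy]methyl}-2-methylcyclohex-2-en-1-one
Product: 7 (2R,3R,4R)-2,3-dihydroxy-4-{[(4-methoxybenzyl)oxy]methyl}-2-methylcyclohexan-1-one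
Conditions: K2OsO2(OH)4 (2 mol%), NMO (1.3 equiv), citric acid (0.75 equiv), t-BuOH/H2O 1:1, rt
Reagents that add atoms: N-methylmorpholine N-oxide, C[N+]1([O-])CCOCC1; water, O
Why: Upjohn-type osmium-catalysed syn-dihydroxylation (citric acid protocol for electron-poor alkenes) occurs on the face anti to the allylic CH2OPMB group, which sets C7 and C8 with both oxygens cis to each other and trans to C1.

**Fragment B (aroyl chloride)**

Step 5
Reactants: 8 methyl acetoacetate (two molecules)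
Product: 10 methyl 2,4-dihydroxy-6-methylbenzoate (methyl orsellinate), via methyl 3,5,7-trioxooctanoate 9 (not isolated)
Conditions: NaH (1.0 equiv), THF, 0 °C; n-BuLi (0.5 equiv), −78 °C→rt; reflux 24 h; 1 M HCl
Reagents that add atoms: none
Why: Claisen condensation of the acetoacetate dianion (γ-carbon) onto the ester of a second acetoacetate, then intramolecular aldol condensation and aromatisation (biomimetic tetraketide cyclisation).

Step 6
Reactants: 10 methyl 2,4-dihydroxy-6-methylbenzoate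
Product: 11 2,4-dihydroxy-6-methylbenzoic acid (orsellinic acid)
Conditions: LiOH·H2O (5 equiv), THF/MeOH/H2O, 60 °C, N2; then 1 M HCl, 0 °C
Reagents that add atoms: lithium hydroxide, [Li+].[OH-]
Why: Saponification; the carboxylate is stable in base, and cold acidification avoids decarboxylation of the free acid.

Step 7
Reactants: 11 2,4-dihydroxy-6-methylbenzoic acid
Product: 12 tert-butyldimethylsilyl 2,4-bis[(tert-butyldimethylsilyl)oxy]-6-methylbenzoate
Conditions: TBSCl (3.5 equiv), imidazole (7 equiv), DMF, 40 °C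
Reagents that add atoms: tert-butyldimethylsilyl chloride, CC(C)(C)[Si](C)(C)Cl
Why: Exhaustive silylation of both phenols and the acid; the silyl ester is the handle for the next step.

Step 8
Reactants: 12 tert-butyldimethylsilyl 2,4-bis[(tert-butyldimethylsilyl)oxy]-6-methylbenzoate
Product: 13 2,4-bis[(tert-butyldimethylsilyl)oxy]-6-methylbenzoyl chloride
Conditions: (COCl)2 (1.2 equiv), DMF (cat.), CH2Cl2, 0 °C→rt; used crude
Reagents that add atoms: oxalyl chloride, O=C(Cl)C(=O)Cl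
Why: Wissner-type conversion of a silyl ester into the acid chloride under neutral conditions, which leaves the aryl silyl ethers intact.

**Union of A and B**

Step 9
Reactants: 7 (2R,3R,4R)-2,3-dihydroxy-4-{[(4-methoxybenzyl)oxy]methyl}-2-methylcyclohexan-1-one; 13 2,4-bis[(tert-butyldimethylsilyl)oxy]-6-methylbenzoyl chloride
Product: 14 (1R,2R,6R)-2-hydroxy-6-{[(4-methoxybenzyl)oxy]methyl}-2-methyl-3-oxocyclohexyl 2,4-bis[(tert-butyldimethylsilyl)oxy]-6-methylbenzoate
Conditions: 13 (1.5 equiv), DMAP (0.5 equiv), Et3N (3 equiv), CH2Cl2, 0→40 °C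
Reagents that add atoms: none
Why: DMAP-mediated acyl transfer (Steglich-type) acylates only the secondary C8 hydroxyl, since the tertiary α-ketol hydroxyl is inert; no stereocentre is touched and the saturated ketone cannot eliminate the new ester.

Step 10
Reactants: 14 (1R,2R,6R)-2-hydroxy-6-{[(4-methoxybenzyl)oxy]methyl}-2-methyl-3-oxocyclohexyl 2,4-bis[(tert-butyldimethylsilyl)oxy]-6-methylbenzoate
Product: 15 (1R,2R,6R)-6-hydroxy-2-{[(4-methoxybenzyl)oxy]methyl}-6-methyl-5-oxocyclohex-3-en-1-yl 2,4-bis[(tert-butyldimethylsilyl)oxy]-6-methylbenzoate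
Conditions: IBX (2.2 equiv), 4-methoxypyridine N-oxide (2.2 equiv), DMSO, 25 °C
Reagents that add atoms: none
Why: Nicolaou IBX dehydrogenation of a ketone to the enone; only C5 carries α-hydrogens (C7 is quaternary), so the C4a=C5 enone forms regiospecifically.

Step 11
Reactants: 15 (1R,2R,6R)-6-hydroxy-2-{[(4-methoxybenzyl)oxy]methyl}-6-methyl-5-oxocyclohex-3-en-1-yl 2,4-bis[(tert-butyldimethylsilyl)oxy]-6-methylbenzoate
Product: 16 (1R,2R,6R)-6-hydroxy-2-(hydroxymethyl)-6-methyl-5-oxocyclohex-3-en-1-yl 2,4-bis[(tert-butyldimethylsilyl)oxy]-6-methylbenzoate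
Conditions: DDQ (1.3 equiv), CH2Cl2/pH 7 buffer 10:1, 0 °C→rt
Reagents that add atoms: none
Why: Oxidative PMB ether cleavage with DDQ is neutral and orthogonal to the aryl silyl ethers, the ester and the enone.

**Fragment C and end game**

Step 12
Reactants: 17 (E)-but-2-enoyl chloride (crotonyl chloride); 18 trimethylsulfoxonium iodide
Product: 20 (3E)-1-[dimethyl(oxo)-λ6-sulfanylidene]pent-3-en-2-one, via dimethylsulfoxonium methylide 19 (not isolated)
Conditions: 18 (2.2 equiv), KOt-Bu (2.2 equiv), THF, reflux 2 h; then 17 (1.0 equiv), 0 °C→rt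
Reagents that add atoms: none
Why: C-acylation of the Corey–Chaykovsky ylide by the acid chloride (acylation is faster than conjugate addition); the second equivalent of ylide deprotonates the acylsulfoxonium salt to give the stabilised ylide.

Step 13
Reactants: 16 (1R,2R,6R)-6-hydroxy-2-(hydroxymethyl)-6-methyl-5-oxocyclohex-3-en-1-yl 2,4-bis[(tert-butyldimethylsilyl)oxy]-6-methylbenzoate; 20 (3E)-1-[dimethyl(oxo)-λ6-sulfanylidene]pent-3-en-2-one
Product: 22 (7R,8R,8aR)-7-hydroxy-7-methyl-6-oxo-3-[(1E)-prop-1-en-1-yl]-6,7,8,8a-tetrahydro-1H-isochromen-8-yl 2,4-bis[(tert-butyldimethylsilyl)oxy]-6-methylbenzoate, via acylmethyl enone 21 (not isolated)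
Conditions: [Cp*RhCl2]2 (4 mol%), AgSbF6 (16 mol%), NaOAc (30 mol%), PivOH (1.0 equiv), 20 (1.5 equiv), HFIP, 45 °C; then PPTS (10 mol%), 4 Å MS, 25 °C
Reagents that add atoms: none
Why: Proposed new method: hydroxyl-directed alkenyl C–H acylmethylation/annulation, in which the primary hydroxyl of 16 binds the cationic Cp*Rh centre (trivalent rhodium) and acetate-assisted concerted metalation–deprotonation cleaves the enone β C4a–H (the only C–H that can close a five-membered oxa-rhodacycle, lying syn-periplanar to the pseudo-equatorial CH2OH); ylide 20 then coordinates and loses DMSO to give a rhodium carbene, 1,1-migratory insertion forms C4–C4a, and protodemetalation by HFIP/PivOH releases 21 with no external oxidant, so the primary alcohol is not oxidised; acid-promoted hemiketalisation and dehydration towards C4 (the only side bearing hydrogens) gives the conjugated 2H-pyran 22 without forming or touching a stereocentre; the closest known reactions are Cp*Rh-catalysed C–H acylmethylation/annulation of arenes and acrylamides with sulfoxonium ylides (isocoumarin, indole and pyridone syntheses) and the hydroxyl-directed Cp*Rh annulation of tertiary benzylic alcohols with alkynes to isochromenes, and what is new is a primary aliphatic hydroxyl directing an enone β-C–H.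

Step 14
Reactants: 22 (7R,8R,8aR)-7-hydroxy-7-methyl-6-oxo-3-[(1E)-prop-1-en-1-yl]-6,7,8,8a-tetrahydro-1H-isochromen-8-yl 2,4-bis[(tert-butyldimethylsilyl)oxy]-6-methylbenzoate
Product: 23 berkazaphilone C
Conditions: HF·pyridine, pyridine, THF, 0 °C→rt
Reagents that add atoms: none
Why: Buffered fluoride cleavage of the two aryl silyl ethers under non-basic conditions avoids acyl migration, C8a epimerisation and elimination of the C8 ester.

**Compound list**
1 | propane-1,3-diol | OCCCO | starting material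
2 | 3-[(4-methoxybenzyl)oxy]propan-1-ol | COc1ccc(COCCCO)cc1 | intermediate
3 | 3-[(4-methoxybenzyl)oxy]propanal | COc1ccc(COCCC=O)cc1 | intermediate
4 | pent-1-en-3-one | C=CC(=O)CC | starting material
5 | (R)-2-{[(4-methoxybenzyl)oxy]methyl}-5-oxoheptanal | O=C[C@@H](COCc1ccc(OC)cc1)CCC(=O)CC | intermediate
6 | (S)-4-{[(4-methoxybenzyl)oxy]methyl}-2-methylcyclohex-2-en-1-one | CC1=C[C@@H](COCc2ccc(OC)cc2)CCC1=O | intermediate
7 | (2R,3R,4R)-2,3-dihydroxy-4-{[(4-methoxybenzyl)oxy]methyl}-2-methylcyclohexan-1-one | C1CC(=O)[C@](C)(O)[C@H](O)[C@H]1COCc2ccc(OC)cc2 | intermediate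
8 | methyl acetoacetate | CC(=O)CC(=O)OC | starting material
9 | methyl 3,5,7-trioxooctanoate | CC(=O)CC(=O)CC(=O)CC(=O)OC | intermediate
10 | methyl 2,4-dihydroxy-6-methylbenzoate | COC(=O)c1c(C)cc(O)cc1O | intermediate
11 | 2,4-dihydroxy-6-methylbenzoic acid | OC(=O)c1c(C)cc(O)cc1O | intermediate
12 | tert-butyldimethylsilyl 2,4-bis[(tert-butyldimethylsilyl)oxy]-6-methylbenzoate | CC(C)(C)[Si](C)(C)OC(=O)c1c(C)cc(O[Si](C)(C)C(C)(C)C)cc1O[Si](C)(C)C(C)(C)C | intermediate
13 | 2,4-bis[(tert-butyldimethylsilyl)oxy]-6-methylbenzoyl chloride | O=C(Cl)c1c(C)cc(O[Si](C)(C)C(C)(C)C)cc1O[Si](C)(C)C(C)(C)C | intermediate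
14 | (1R,2R,6R)-2-hydroxy-6-{[(4-methoxybenzyl)oxy]methyl}-2-methyl-3-oxocyclohexyl 2,4-bis[(tert-butyldimethylsilyl)oxy]-6-methylbenzoate | C1CC(=O)[C@](C)(O)[C@H](OC(=O)c2c(C)cc(O[Si](C)(C)C(C)(C)C)cc2O[Si](C)(C)C(C)(C)C)[C@H]1COCc3ccc(OC)cc3 | intermediate
15 | (1R,2R,6R)-6-hydroxy-2-{[(4-methoxybenzyl)oxy]methyl}-6-methyl-5-oxocyclohex-3-en-1-yl 2,4-bis[(tert-butyldimethylsilyl)oxy]-6-methylbenzoate | C1=CC(=O)[C@](C)(O)[C@H](OC(=O)c2c(C)cc(O[Si](C)(C)C(C)(C)C)cc2O[Si](C)(C)C(C)(C)C)[C@H]1COCc3ccc(OC)cc3 | intermediate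
16 | (1R,2R,6R)-6-hydroxy-2-(hydroxymethyl)-6-methyl-5-oxocyclohex-3-en-1-yl 2,4-bis[(tert-butyldimethylsilyl)oxy]-6-methylbenzoate | C1=CC(=O)[C@](C)(O)[C@H](OC(=O)c2c(C)cc(O[Si](C)(C)C(C)(C)C)cc2O[Si](C)(C)C(C)(C)C)[C@H]1CO | intermediate
17 | (E)-but-2-enoyl chloride | C/C=C/C(Cl)=O | starting material
18 | trimethylsulfoxonium iodide | C[S+](C)(C)=O.[I-] | starting material
19 | dimethylsulfoxonium methylide | C=S(C)(C)=O | intermediate
20 | (3E)-1-[dimethyl(oxo)-λ6-sulfanylidene]pent-3-en-2-one | C/C=C/C(=O)C=S(C)(C)=O | intermediate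
21 | (1R,2R,6R)-6-hydroxy-2-(hydroxymethyl)-6-methyl-5-oxo-3-[(3E)-2-oxopent-3-en-1-yl]cyclohex-3-en-1-yl 2,4-bis[(tert-butyldimethylsilyl)oxy]-6-methylbenzoate | C/C=C/C(=O)CC1=CC(=O)[C@](C)(O)[C@H](OC(=O)c2c(C)cc(O[Si](C)(C)C(C)(C)C)cc2O[Si](C)(C)C(C)(C)C)[C@H]1CO | intermediate
22 | (7R,8R,8aR)-7-hydroxy-7-methyl-6-oxo-3-[(1E)-prop-1-en-1-yl]-6,7,8,8a-tetrahydro-1H-isochromen-8-yl 2,4-bis[(tert-butyldimethylsilyl)oxy]-6-methylbenzoate | C/C=C/C1=CC2=CC(=O)[C@](C)(O)[C@H](OC(=O)c3c(C)cc(O[Si](C)(C)C(C)(C)C)cc3O[Si](C)(C)C(C)(C)C)[C@H]2CO1 | intermediate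
23 | berkazaphilone C, (7R,8R,8aR)-7-hydroxy-7-methyl-6-oxo-3-[(1E)-prop-1-en-1-yl]-6,7,8,8a-tetrahydro-1H-isochromen-8-yl 2,4-dihydroxy-6-methylbenzoate | C/C=C/C1=CC2=CC(=O)[C@](C)(O)[C@H](OC(=O)c3c(C)cc(O)cc3O)[C@H]2CO1 | target

**Step count**
Total: 14 steps. Longest linear sequence: 9 steps (1, 2, 3, 4, 9, 10, 11, 13, 14), i.e. 9 of 14.

**Steps most likely to fail**

Step 13 (the new rhodium step). A primary aliphatic hydroxyl is a weak directing group, the α-ketol may sequester the catalyst, and ylide decomposition may outrun C–H activation. The fallback uses known chemistry, sets out from 15 and comes back at 22. The zinc acetylide of commercial (E)-pent-3-en-1-yne (n-BuLi, ZnBr2) is added to enone 15 in the presence of TMSOTf (silyl-triflate-promoted conjugate alkynylation, which also silylates the tertiary hydroxyl) to give the 3-alkynyl bis-trimethylsilyl enol ether F1. Saegusa–Ito oxidation with Pd(OAc)2 in MeCN (divalent palladium) restores the enone as the 3-alkynyl cyclohexenone F2. DDQ and then citric acid in MeOH remove the PMB and tertiary TMS groups to give the ynenone diol F3. Ph3PAuNTf2 (2 mol%, CH2Cl2) catalyses the 6-endo-dig hydroalkoxylation at the δ-carbon of the ynenone and delivers 22.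

Step 9 (esterification). A 2,6-disubstituted aroyl chloride must acylate a secondary alcohol flanked by a quaternary and a tertiary carbon. The fallback sets out from 11 and 7 and comes back at 14. Acid 11 is condensed with acetone (TFAA, TFA) to the acetonide 7-hydroxy-2,2,5-trimethyl-4H-1,3-benzodioxin-4-one F4, which is silylated (TBSCl, imidazole) to the silyl ether F5. Irradiation of F5 at 300 nm in CH2Cl2 with 7 generates the planar quinoketene, which acylates hindered alcohols under neutral conditions and gives the salicylate ester F6. Silylation of the remaining chelated phenol (TBSCl, imidazole, DMF, 40 °C) gives 14.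

Step 10 (desaturation). The hindered α-ketol may react sluggishly with IBX, and the enone product is sensitive to elimination. The fallback sets out from 14 and comes back at 15. LiHMDS with TMSCl as internal quench (THF, −78 °C) gives the bis-trimethylsilyl enol ether F7. Saegusa–Ito oxidation with Pd(OAc)2 (MeCN, rt) gives the silyl-protected enone F8. Citric acid in MeOH removes the tertiary TMS ether to give 15.

Further compounds
F1 | step 13 | (1R,2R,6R)-2-methyl-6-{[(4-methoxybenzyl)oxy]methyl}-5-[(3E)-pent-3-en-1-yn-1-yl]-2,3-bis[(trimethylsilyl)oxy]cyclohex-3-en-1-yl 2,4-bis[(tert-butyldimethylsilyl)oxy]-6-methylbenzoate (C5 epimers) | C/C=C/C#CC1C=C(O[Si](C)(C)C)[C@](C)(O[Si](C)(C)C)[C@H](OC(=O)c2c(C)cc(O[Si](C)(C)C(C)(C)C)cc2O[Si](C)(C)C(C)(C)C)[C@H]1COCc3ccc(OC)cc3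
F2 | step 13 | (1R,2R,6R)-2-{[(4-methoxybenzyl)oxy]methyl}-6-methyl-5-oxo-3-[(3E)-pent-3-en-1-yn-1-yl]-6-[(trimethylsilyl)oxy]cyclohex-3-en-1-yl 2,4-bis[(tert-butyldimethylsilyl)oxy]-6-methylbenzoate | C/C=C/C#CC1=CC(=O)[C@](C)(O[Si](C)(C)C)[C@H](OC(=O)c2c(C)cc(O[Si](C)(C)C(C)(C)C)cc2O[Si](C)(C)C(C)(C)C)[C@H]1COCc3ccc(OC)cc3
F3 | step 13 | (1R,2R,6R)-6-hydroxy-2-(hydroxymethyl)-6-methyl-5-oxo-3-[(3E)-pent-3-en-1-yn-1-yl]cyclohex-3-en-1-yl 2,4-bis[(tert-butyldimethylsilyl)oxy]-6-methylbenzoate | C/C=C/C#CC1=CC(=O)[C@](C)(O)[C@H](OC(=O)c2c(C)cc(O[Si](C)(C)C(C)(C)C)cc2O[Si](C)(C)C(C)(C)C)[C@H]1CO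
F4 | step 9 | 7-hydroxy-2,2,5-trimethyl-4H-1,3-benzodioxin-4-one | CC1(C)OC(=O)c2c(C)cc(O)cc2O1
F5 | step 9 | 7-[(tert-butyldimethylsilyl)oxy]-2,2,5-trimethyl-4H-1,3-benzodioxin-4-one | CC1(C)OC(=O)c2c(C)cc(O[Si](C)(C)C(C)(C)C)cc2O1
F6 | step 9 | (1R,2R,6R)-2-hydroxy-6-{[(4-methoxybenzyl)oxy]methyl}-2-methyl-3-oxocyclohexyl 4-[(tert-butyldimethylsilyl)oxy]-2-hydroxy-6-methylbenzoate | C1CC(=O)[C@](C)(O)[C@H](OC(=O)c2c(C)cc(O[Si](C)(C)C(C)(C)C)cc2O)[C@H]1COCc3ccc(OC)cc3
F7 | step 10 | (1R,2R,6R)-6-{[(4-methoxybenzyl)oxy]methyl}-2-methyl-2,3-bis[(trimethylsilyl)oxy]cyclohex-3-en-1-yl 2,4-bis[(tert-butyldimethylsilyl)oxy]-6-methylbenzoate | C1C=C(O[Si](C)(C)C)[C@](C)(O[Si](C)(C)C)[C@H](OC(=O)c2c(C)cc(O[Si](C)(C)C(C)(C)C)cc2O[Si](C)(C)C(C)(C)C)[C@H]1COCc3ccc(OC)cc3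
F8 | step 10 | (1R,2R,6R)-2-{[(4-methoxybenzyl)oxy]methyl}-6-methyl-5-oxo-6-[(trimethylsilyl)oxy]cyclohex-3-en-1-yl 2,4-bis[(tert-butyldimethylsilyl)oxy]-6-methylbenzoate | C1=CC(=O)[C@](C)(O[Si](C)(C)C)[C@H](OC(=O)c2c(C)cc(O[Si](C)(C)C(C)(C)C)cc2O[Si](C)(C)C(C)(C)C)[C@H]1COCc3ccc(OC)cc3
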